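**Plan**

- Numbering: C1 = oxolane CH bearing C15 (the CMe2–O carbon), C2 = oxolane CH2, C3 = OCH, C4 = CH(CO2Me), C5–C6, C7=C8(CO2Me), C9–C10, C11=C12(Me), C13–C14 back to C1. Feature: C3 is an ether carbon of the oxolane and its neighbour C4 is an ester α-carbon, so the ring bond C2–C3 maps onto a C2 radical closing on a β-alkoxyacrylate C15–O–C3H=C4(C5)–CO2Me.
- Retrosynthesis: cut C7=C8 (ring-closing Horner–Wadsworth–Emmons), then C12–C13 (B-alkyl Suzuki–Miyaura), then C2–C3 together with C4–H (radical 5-exo closure and hydrogen transfer), then C4–C5 (Suzuki–Miyaura on an α-iodoacrylate) and O–C3 (phosphine-catalysed addition to methyl propiolate).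
- Forward: prenol → epoxy alcohol → vinyl diol (C1, C15) → tert-alkyl β-alkoxyacrylate → C5–C7 chain → oxolane (first ring, step 9); the C9–C12 phosphonate arm is then joined at C12–C13 and the 14-membered carbocycle closes last.
- Stereochemistry: C1 from Sharpless epoxidation followed by invertive cuprate opening; C3 and C4 relayed from C1 in the radical step; 11Z from the iodo-ylide olefination and a retentive coupling; 7E from the Horner–Wadsworth–Emmons closure.

Key step: step 9

Remark: 8 is a diastereomer mixture and the phosphonate-bearing carbon (C8) of 26, 28 and 29 is uncontrolled; these centres disappear in steps 5 and 16, so the compounds are carried as mixtures.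

**Route**

Step 1
Reactants: 1 prenol (3-methylbut-2-en-1-ol)
Product: 2 [(2S)-3,3-dimethyloxiran-2-yl]methanol
Conditions: Ti(OiPr)4 (5 mol %), L-(+)-DIPT (6 mol %), t-BuOOH, 4 Å MS, CH2Cl2, −20 °C
Reagents that add atoms: tert-butyl hydroperoxide, CC(C)(C)OO
Why: Catalytic Sharpless asymmetric epoxidation of a primary allylic alcohol, in which the titanium–L-(+)-tartrate complex delivers the peroxide oxygen to one alkene face and so sets the (2S) centre, the future C1 before inversion.

Step 2
Reactants: 2 [(2S)-3,3-dimethyloxiran-2-yl]methanol; 3 vinylmagnesium bromide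
Product: 4 (2R)-2-ethenyl-3-methylbutane-1,3-diol
Conditions: 3 (3 equiv), CuI (10 mol %), THF, −30 → 0 °C
Reagents that add atoms: none
Why: Copper-catalysed Grignard opening of a 2,3-epoxy alcohol, an SN2 attack at the secondary epoxide carbon (the other one is fully substituted) that inverts it and so turns the (2S)-epoxide into the (R)-configured, vinyl-bearing C1 of a 1,3-diol.

Step 3
Reactants: 4 (2R)-2-ethenyl-3-methylbutane-1,3-diol
Product: 5 (3R)-3-[(tert-butyldiphenylsilyloxy)methyl]-2-methylpent-4-en-2-ol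
Conditions: TBDPSCl, imidazole, CH2Cl2, 0 °C → rt
Reagents that add atoms: tert-butyl(chloro)diphenylsilane, CC(C)(C)[Si](Cl)(c1ccccc1)c1ccccc1
Why: Silyl ether formation is selective for the primary hydroxyl because the tertiary hydroxyl is too hindered for this silyl chloride, and the robust TBDPS group is chosen to survive the acidic iodination of step 5.

Step 4
Reactants: 5 (3R)-3-[(tert-butyldiphenylsilyloxy)methyl]-2-methylpent-4-en-2-ol; 6 methyl propiolate
Product: 7 methyl (2E)-3-{[(3R)-3-[(tert-butyldiphenylsilyloxy)methyl]-2-methylpent-4-en-2-yl]oxy}prop-2-enoate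
Conditions: PMe3 (20 mol %), CH2Cl2, 0 °C → rt
Reagents that add atoms: none
Why: Trimethylphosphine-catalysed oxa-Michael addition (hydroalkoxylation) to methyl propiolate, which also works for tertiary alcohols and gives the (E)-β-alkoxyacrylate by addition of the alkoxide to the β-phosphonium acrylate and loss of the phosphine.

Step 5
Reactants: 7 methyl (2E)-3-{[(3R)-3-[(tert-butyldiphenylsilyloxy)methyl]-2-methylpent-4-en-2-yl]oxy}prop-2-enoate
Product: 9 methyl (2Z)-2-iodo-3-{[(3R)-3-[(tert-butyldiphenylsilyloxy)methyl]-2-methylpent-4-en-2-yl]oxy}prop-2-enoate, via iodoacetate adduct 8 (not isolated)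
Conditions: NIS, AcOH, CH2Cl2, 0 °C → rt; then Et3N, 0 °C
Reagents that add atoms: N-iodosuccinimide, O=C1CCC(=O)N1I
Why: Electrophilic iodoacetoxylation of the vinylogous carbonate (far more nucleophilic than the terminal vinyl group) followed by E1cB loss of acetic acid, the standard conversion of (E)-β-alkoxyacrylates into (Z)-α-iodo-β-alkoxyacrylates.

Step 6
Reactants: 9 methyl (2Z)-2-iodo-3-{[(3R)-3-[(tert-butyldiphenylsilyloxy)methyl]-2-methylpent-4-en-2-yl]oxy}prop-2-enoate; 10 3,3-diethoxyprop-1-ene (acrolein diethyl acetal)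
Product: 12 methyl (2E)-2-({[(3R)-3-[(tert-butyldiphenylsilyloxy)methyl]-2-methylpent-4-en-2-yl]oxy}methylidene)-5,5-diethoxypentanoate, via alkylborane 11 (not isolated)
Conditions: 10 (1.6 equiv), 9-BBN (1.5 equiv), THF, 0 °C → rt; then 9, PdCl2(dppf) (5 mol %), AsPh3, Cs2CO3, DMF/H2O, rt
Reagents that add atoms: none
Why: Anti-Markovnikov hydroboration of 10 with 9-BBN and B-alkyl Suzuki–Miyaura coupling with the α-iodoacrylate under the mild conditions used for α-iodoenones, with retention of alkene geometry so that the C5–C7 chain ends cis to oxygen (E) and the alkene of 9 is left alone because no free borane remains.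

Step 7
Reactants: 12 methyl (2E)-2-({[(3R)-3-[(tert-butyldiphenylsilyloxy)methyl]-2-methylpent-4-en-2-yl]oxy}methylidene)-5,5-diethoxypentanoate
Product: 13 methyl (2E)-5,5-diethoxy-2-({[(3R)-3-(hydroxymethyl)-2-methylpent-4-en-2-yl]oxy}methylidene)pentanoate
Conditions: Bu4NF, AcOH (1:1), THF, rt
Reagents that add atoms: none
Why: Fluoride desilylation of the primary silyl ether, buffered with acetic acid so that no free alkoxide can add to the acrylate and the acetal stays intact.

Step 8
Reactants: 13 methyl (2E)-5,5-diethoxy-2-({[(3R)-3-(hydroxymethyl)-2-methylpent-4-en-2-yl]oxy}methylidene)pentanoate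
Product: 14 methyl (2E)-5,5-diethoxy-2-({[(3S)-3-(iodomethyl)-2-methylpent-4-en-2-yl]oxy}methylidene)pentanoate
Conditions: I2, PPh3, imidazole, CH2Cl2, 0 °C → rt
Reagents that add atoms: iodine, II
Why: Appel-type iodination of the primary alcohol through its alkoxyphosphonium salt, with imidazole keeping the medium non-acidic for the acetal and the enol ether (the descriptor changes to S only because iodine outranks oxygen).

Step 9
Reactants: 14 methyl (2E)-5,5-diethoxy-2-({[(3S)-3-(iodomethyl)-2-methylpent-4-en-2-yl]oxy}methylidene)pentanoate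
Product: 15 methyl (2S)-2-[(2S,4S)-4-ethenyl-5,5-dimethyloxolan-2-yl]-5,5-diethoxypentanoate
Conditions: Bu3SnH (1.5 equiv, slow addition), Et3B (0.3 equiv), air, toluene (0.01 M), −78 °C
Reagents that add atoms: none
Why: Ethyl radicals from Et3B/O2 start a tin chain in which Bu3Sn• abstracts iodine from C2, the primary radical adds to C3 (the β-carbon of the vinylogous carbonate) to form C2–C3, and the tertiary α-ester radical at C4 takes hydrogen from Bu3SnH. The closest known reaction type is the tin hydride cyclisation of β-alkoxyacrylates and β-alkoxymethacrylates to 2-substituted oxacycles with hydrogen transfer next to the new ring. The oxolane O–C3–C2–C1–C15 closes in the 5-exo-trig mode. C3 is set by the C1 centre through a chair-like transition state (the boat would twist the O–C3=C4–C=O conjugation) with the C1 vinyl group pseudoequatorial, which should place the C3 side chain trans to it (3S). C4 is set by C3: in the radical the C3–H bond eclipses the ester plane to avoid allylic strain and Bu3SnH approaches anti to ring carbon C2 (exocyclic effect), giving the 3,4-anti (4S) product. The step needs closure to outrun direct reduction and 1,2-vinyl migration of the C2 radical, which the pairing of a nucleophilic radical with an electron-poor alkene, the gem-dimethyl group in the tether and dilute hydride at −78 °C secure, and the 2,4-trans C4 radical cannot reach the vinyl group for a second closure.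

Step 10
Reactants: 16 3-(tert-butyldimethylsilyloxy)propanal; 17 ethyltriphenylphosphonium iodide
Product: 21 tert-butyl{[(3Z)-4-iodopent-3-en-1-yl]oxy}dimethylsilane, via ethylidenetriphenylphosphorane 18 (not isolated), via (1-iodoethyl)triphenylphosphonium iodide 19 (not isolated), via (1-iodoethylidene)triphenylphosphorane 20 (not isolated)
Conditions: 17, n-BuLi, THF, rt; I2, −78 °C; NaN(SiMe3)2, −20 °C; then 16, −78 → −20 °C
Reagents that add atoms: iodine, II
Why: Stork–Zhao-type Wittig olefination with the non-stabilised α-iodo ylide (made by iodination of the ethylidene ylide and deprotonation), whose kinetically formed cis-oxaphosphetane gives the (Z)-2-iodoalkene with iodine cis to the chain.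

Step 11
Reactants: 21 tert-butyl{[(3Z)-4-iodopent-3-en-1-yl]oxy}dimethylsilane
Product: 22 (3Z)-4-iodopent-3-en-1-ol
Conditions: CSA (10 mol %), MeOH/CH2Cl2, 0 °C
Reagents that add atoms: none
Why: Acid-catalysed methanolysis cleaves the primary TBS ether while the vinyl iodide is inert.

Step 12
Reactants: 22 (3Z)-4-iodopent-3-en-1-ol
Product: 23 (2Z)-2,5-diiodopent-2-ene
Conditions: I2, PPh3, imidazole, CH2Cl2, 0 °C
Reagents that add atoms: iodine, II
Why: Appel-type iodination of the primary homoallylic alcohol, which leaves the vinyl iodide and its geometry untouched.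

Step 13
Reactants: 23 (2Z)-2,5-diiodopent-2-ene; 24 methyl diethylphosphonoacetate
Product: 26 methyl (5Z)-2-(diethoxyphosphoryl)-6-iodohept-5-enoate (racemic), via sodium phosphonoacetate 25 (not isolated)
Conditions: 24 (3 equiv), NaH, THF/DMF, 0 °C; then 23, rt → 50 °C
Reagents that add atoms: none
Why: SN2 C-alkylation of the stabilised phosphonoacetate carbanion by the primary iodide (the vinyl iodide cannot react), with excess phosphonate to suppress dialkylation and the new C8 centre left uncontrolled because it is removed in step 16.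

Step 14
Reactants: 15 methyl (2S)-2-[(2S,4S)-4-ethenyl-5,5-dimethyloxolan-2-yl]-5,5-diethoxypentanoate; 26 methyl (5Z)-2-(diethoxyphosphoryl)-6-iodohept-5-enoate
Product: 28 methyl (2S)-2-[(2S,4R)-4-[(3Z)-7-(diethoxyphosphoryl)-8-methoxy-3-methyl-8-oxooct-3-en-1-yl]-5,5-dimethyloxolan-2-yl]-5,5-diethoxypentanoate (epimers at the phosphonate carbon), via alkylborane 27 (not isolated)
Conditions: 15, 9-BBN, THF, rt; then 26, PdCl2(dppf) (10 mol %), AsPh3, Cs2CO3, DMF/H2O, rt
Reagents that add atoms: none
Why: 9-BBN hydroborates only the monosubstituted vinyl group (esters and acetal are inert) and B-alkyl Suzuki–Miyaura coupling with the (Z)-vinyl iodide forms C12–C13 with retention, which fixes the 11Z alkene (the C1 descriptor becomes R only through the change in substituent priority).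

Step 15
Reactants: 28 methyl (2S)-2-[(2S,4R)-4-[(3Z)-7-(diethoxyphosphoryl)-8-methoxy-3-methyl-8-oxooct-3-en-1-yl]-5,5-dimethyloxolan-2-yl]-5,5-diethoxypentanoate
Product: 29 methyl (2S)-2-[(2S,4R)-4-[(3Z)-7-(diethoxyphosphoryl)-8-methoxy-3-methyl-8-oxooct-3-en-1-yl]-5,5-dimethyloxolan-2-yl]-5-oxopentanoate (epimers at the phosphonate carbon)
Conditions: aq. HCl (1 M), THF, rt
Reagents that add atoms: water, O
Why: Acid hydrolysis of the diethyl acetal releases the C7 aldehyde under conditions too mild to touch the esters, the phosphonate or the oxolane, and avoids a free δ-hydroxy ester that could lactonise.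

Step 16
Reactants: 29 methyl (2S)-2-[(2S,4R)-4-[(3Z)-7-(diethoxyphosphoryl)-8-methoxy-3-methyl-8-oxooct-3-en-1-yl]-5,5-dimethyloxolan-2-yl]-5-oxopentanoate
Product: 30 dimethyl (1R,4Z,8E,12S,13S)-4,15,15-trimethyl-14-oxabicyclo[11.2.1]hexadeca-4,8-diene-8,12-dicarboxylate (target CNP0164914.1; 1R,3S,4S,7E,11Z in the numbering of the plan)
Conditions: LiCl, DBU, MeCN, rt, syringe-pump addition of 29 (final 1 mM)
Reagents that add atoms: none
Why: Intramolecular Horner–Wadsworth–Emmons olefination under Masamune–Roush conditions at high dilution closes the 14-membered ring at C7=C8, the lithium-chelated pathway giving the ester trans to C6 (7E), a geometry that places the two ring branches cis on the alkene as the ring requires, while the mild base leaves C4 untouched.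

**Compound list**

1 | prenol (3-methylbut-2-en-1-ol) | CC(C)=CCO | starting material
2 | [(2S)-3,3-dimethyloxiran-2-yl]methanol | OC[C@@H]1OC1(C)C | intermediate
3 | vinylmagnesium bromide | C=C[Mg]Br | starting material
4 | (2R)-2-ethenyl-3-methylbutane-1,3-diol | OC[C@@H](C=C)C(C)(C)O | intermediate
5 | (3R)-3-[(tert-butyldiphenylsilyloxy)methyl]-2-methylpent-4-en-2-ol | CC(C)(C)[Si](c1ccccc1)(c1ccccc1)OC[C@@H](C=C)C(C)(C)O | intermediate
6 | methyl propiolate | COC(=O)C#C | starting material
7 | methyl (2E)-3-{[(3R)-3-[(tert-butyldiphenylsilyloxy)methyl]-2-methylpent-4-en-2-yl]oxy}prop-2-enoate | CC(C)(C)[Si](c1ccccc1)(c1ccccc1)OC[C@@H](C=C)C(C)(C)O/C=C/C(=O)OC | intermediate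
8 | methyl 3-acetoxy-2-iodo-3-{[(3R)-3-[(tert-butyldiphenylsilyloxy)methyl]-2-methylpent-4-en-2-yl]oxy}propanoate (diastereomer mixture) | CC(C)(C)[Si](c1ccccc1)(c1ccccc1)OC[C@@H](C=C)C(C)(C)OC(OC(C)=O)C(I)C(=O)OC | intermediate
9 | methyl (2Z)-2-iodo-3-{[(3R)-3-[(tert-butyldiphenylsilyloxy)methyl]-2-methylpent-4-en-2-yl]oxy}prop-2-enoate | CC(C)(C)[Si](c1ccccc1)(c1ccccc1)OC[C@@H](C=C)C(C)(C)O/C=C(\I)C(=O)OC | intermediate
10 | 3,3-diethoxyprop-1-ene (acrolein diethyl acetal) | C=CC(OCC)OCC | starting material
11 | 9-(3,3-diethoxypropyl)-9-borabicyclo[3.3.1]nonane | CCOC(CCB1C2CCCC1CCC2)OCC | intermediate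
12 | methyl (2E)-2-({[(3R)-3-[(tert-butyldiphenylsilyloxy)methyl]-2-methylpent-4-en-2-yl]oxy}methylidene)-5,5-diethoxypentanoate | CC(C)(C)[Si](c1ccccc1)(c1ccccc1)OC[C@@H](C=C)C(C)(C)O/C=C(\CCC(OCC)OCC)C(=O)OC | intermediate
13 | methyl (2E)-5,5-diethoxy-2-({[(3R)-3-(hydroxymethyl)-2-methylpent-4-en-2-yl]oxy}methylidene)pentanoate | OC[C@@H](C=C)C(C)(C)O/C=C(\CCC(OCC)OCC)C(=O)OC | intermediate
14 | methyl (2E)-5,5-diethoxy-2-({[(3S)-3-(iodomethyl)-2-methylpent-4-en-2-yl]oxy}methylidene)pentanoate | IC[C@@H](C=C)C(C)(C)O/C=C(\CCC(OCC)OCC)C(=O)OC | intermediate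
15 | methyl (2S)-2-[(2S,4S)-4-ethenyl-5,5-dimethyloxolan-2-yl]-5,5-diethoxypentanoate | CCOC(CC[C@H](C(=O)OC)[C@@H]1C[C@@H](C=C)C(C)(C)O1)OCC | intermediate
16 | 3-(tert-butyldimethylsilyloxy)propanal | CC(C)(C)[Si](C)(C)OCCC=O | starting material
17 | ethyltriphenylphosphonium iodide | CC[P+](c1ccccc1)(c1ccccc1)c1ccccc1.[I-] | starting material
18 | ethylidenetriphenylphosphorane | CC=P(c1ccccc1)(c1ccccc1)c1ccccc1 | intermediate
19 | (1-iodoethyl)triphenylphosphonium iodide | CC(I)[P+](c1ccccc1)(c1ccccc1)c1ccccc1.[I-] | intermediate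
20 | (1-iodoethylidene)triphenylphosphorane | CC(I)=P(c1ccccc1)(c1ccccc1)c1ccccc1 | intermediate
21 | tert-butyl{[(3Z)-4-iodopent-3-en-1-yl]oxy}dimethylsilane | CC(C)(C)[Si](C)(C)OCC/C=C(/C)I | intermediate
22 | (3Z)-4-iodopent-3-en-1-ol | OCC/C=C(/C)I | intermediate
23 | (2Z)-2,5-diiodopent-2-ene | ICC/C=C(/C)I | intermediate
24 | methyl diethylphosphonoacetate | CCOP(=O)(CC(=O)OC)OCC | starting material
25 | sodium salt of methyl diethylphosphonoacetate | CCOP(=O)(OCC)[CH-]C(=O)OC.[Na+] | intermediate
26 | methyl (5Z)-2-(diethoxyphosphoryl)-6-iodohept-5-enoate (racemic) | CCOP(=O)(OCC)C(CC/C=C(/C)I)C(=O)OC | intermediate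
27 | methyl (2S)-2-[(2S,4R)-4-[2-(9-borabicyclo[3.3.1]nonan-9-yl)ethyl]-5,5-dimethyloxolan-2-yl]-5,5-diethoxypentanoate | CCOC(CC[C@H](C(=O)OC)[C@@H]1C[C@@H](CCB2C3CCCC2CCC3)C(C)(C)O1)OCC | intermediate
28 | methyl (2S)-2-[(2S,4R)-4-[(3Z)-7-(diethoxyphosphoryl)-8-methoxy-3-methyl-8-oxooct-3-en-1-yl]-5,5-dimethyloxolan-2-yl]-5,5-diethoxypentanoate (epimers at the phosphonate carbon) | CCOC(CC[C@H](C(=O)OC)[C@@H]1C[C@@H](CC/C(C)=C\CCC(P(=O)(OCC)OCC)C(=O)OC)C(C)(C)O1)OCC | intermediate
29 | methyl (2S)-2-[(2S,4R)-4-[(3Z)-7-(diethoxyphosphoryl)-8-methoxy-3-methyl-8-oxooct-3-en-1-yl]-5,5-dimethyloxolan-2-yl]-5-oxopentanoate (epimers at the phosphonate carbon) | O=CCC[C@H](C(=O)OC)[C@@H]1C[C@@H](CC/C(C)=C\CCC(P(=O)(OCC)OCC)C(=O)OC)C(C)(C)O1 | intermediate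
30 | dimethyl (1R,4Z,8E,12S,13S)-4,15,15-trimethyl-14-oxabicyclo[11.2.1]hexadeca-4,8-diene-8,12-dicarboxylate (CNP0164914.1) | COC(=O)/C1=C/CC[C@H](C(=O)OC)[C@@H]2C[C@@H](CC/C(C)=C\CC1)C(C)(C)O2 | target

**Step count and risks**

Total step count: 16. Longest linear sequence: 12 steps (steps 1–9, then 14–16); steps 10–13 are a four-step branch that joins at step 14.

The three steps most likely to fail:

Step 9. The relay from C1 to C3 is a 1,3-induction through a chair-like transition state, and it may be weak here. The gem-dimethyl carbon C15 next to C1 gives the pseudoequatorial vinyl group two gauche contacts, and the ring oxygen removes the syn-axial hydrogen that normally penalises the pseudoaxial alternative. Closure may therefore lose its 2,4-trans preference and deliver the 2,4-cis oxolane alongside 15. Hydrogen transfer at C4 would also lose facial selectivity if the chain only propagated at higher temperature. In the fallback, C3 would be set under thermodynamic control and C4 in a separate radical step. It sets out from 15 as obtained in step 9, mixed with its diastereomers. NaOMe in MeOH at 50 °C should open and re-close the oxolane by reversible retro-oxa-Michael/oxa-Michael addition. In the closed ring the vinyl group should avoid the flanking methyl groups by sitting pseudoaxial, which lets a trans C3 side chain sit pseudoequatorial, so the mixture should drain into the 2,4-trans pair: 15 and its C4 epimer, methyl (2R)-2-[(2S,4S)-4-ethenyl-5,5-dimethyloxolan-2-yl]-5,5-diethoxypentanoate F1. Without separation, LiN(iPr)2 (THF, −78 °C) and PhSeBr should give methyl 2-[(2S,4S)-4-ethenyl-5,5-dimethyloxolan-2-yl]-5,5-diethoxy-2-(phenylselanyl)pentanoate F2. Bu3SnH/Et3B/air at −78 °C should then regenerate the C4 radical from both epimers and reduce it anti to C2, free of the constraints of the cyclisation. The fallback comes back to the route at 15.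

Step 16. Intermolecular olefination may outrun ring closure and give oligomers, or the alkene geometry may be scrambled because it is set while the ring forms. In the fallback, C7=C8 would be made between two molecules and the ring closed at C12–C13 instead. It sets out from 15. Aqueous HCl in THF should give methyl (2S)-2-[(2S,4S)-4-ethenyl-5,5-dimethyloxolan-2-yl]-5-oxopentanoate F3. Horner–Wadsworth–Emmons reaction with 26 (LiCl, DBU, MeCN) should give dimethyl (2E,6S)-6-[(2S,4S)-4-ethenyl-5,5-dimethyloxolan-2-yl]-2-[(3Z)-4-iodopent-3-en-1-yl]hept-2-enedioate F4, whose geometric isomers can be separated at this open-chain stage. 9-BBN should add only to the terminal vinyl group to give the alkylborane dimethyl (2E,6S)-6-[(2S,4R)-4-[2-(9-borabicyclo[3.3.1]nonan-9-yl)ethyl]-5,5-dimethyloxolan-2-yl]-2-[(3Z)-4-iodopent-3-en-1-yl]hept-2-enedioate F5. Slow addition of F5 to PdCl2(dppf), AsPh3 and Cs2CO3 in DMF/THF/H2O (macrocyclic B-alkyl Suzuki–Miyaura coupling) should close the ring. The fallback comes back to the route at 30.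

Step 14. The carbonate base may deprotonate the phosphonoacetate C–H of 26. The carbanion could then attack the vinylpalladium intermediate (five-membered ring closure), or the phosphonoacetate ester could be hydrolysed, so that 26 is consumed before transmetalation. In the fallback the phosphonate would be introduced after the coupling. It sets out from 15 (through its alkylborane 27) and the silyl ether 21. The same coupling conditions should give methyl (2S)-2-[(2S,4R)-4-[(3Z)-6-(tert-butyldimethylsilyloxy)-3-methylhex-3-en-1-yl]-5,5-dimethyloxolan-2-yl]-5,5-diethoxypentanoate F6. Bu4NF/AcOH in THF should free methyl (2S)-5,5-diethoxy-2-[(2S,4R)-4-[(3Z)-6-hydroxy-3-methylhex-3-en-1-yl]-5,5-dimethyloxolan-2-yl]pentanoate F7. I2/PPh3/imidazole should give methyl (2S)-5,5-diethoxy-2-[(2S,4R)-4-[(3Z)-6-iodo-3-methylhex-3-en-1-yl]-5,5-dimethyloxolan-2-yl]pentanoate F8. Alkylation of the sodium phosphonoacetate 25 (from 24 and NaH, THF/DMF) with F8 comes back to the route at 28.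

**Further compounds**

F1 | step 9 | methyl (2R)-2-[(2S,4S)-4-ethenyl-5,5-dimethyloxolan-2-yl]-5,5-diethoxypentanoate | CCOC(CC[C@@H](C(=O)OC)[C@@H]1C[C@@H](C=C)C(C)(C)O1)OCC
F2 | step 9 | methyl 2-[(2S,4S)-4-ethenyl-5,5-dimethyloxolan-2-yl]-5,5-diethoxy-2-(phenylselanyl)pentanoate (epimers at the selenium-bearing carbon) | CCOC(CCC([Se]c1ccccc1)(C(=O)OC)[C@@H]1C[C@@H](C=C)C(C)(C)O1)OCC
F3 | step 16 | methyl (2S)-2-[(2S,4S)-4-ethenyl-5,5-dimethyloxolan-2-yl]-5-oxopentanoate | O=CCC[C@H](C(=O)OC)[C@@H]1C[C@@H](C=C)C(C)(C)O1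
F4 | step 16 | dimethyl (2E,6S)-6-[(2S,4S)-4-ethenyl-5,5-dimethyloxolan-2-yl]-2-[(3Z)-4-iodopent-3-en-1-yl]hept-2-enedioate | COC(=O)/C(CC/C=C(/C)I)=C/CC[C@H](C(=O)OC)[C@@H]1C[C@@H](C=C)C(C)(C)O1
F5 | step 16 | dimethyl (2E,6S)-6-[(2S,4R)-4-[2-(9-borabicyclo[3.3.1]nonan-9-yl)ethyl]-5,5-dimethyloxolan-2-yl]-2-[(3Z)-4-iodopent-3-en-1-yl]hept-2-enedioate | COC(=O)/C(CC/C=C(/C)I)=C/CC[C@H](C(=O)OC)[C@@H]1C[C@@H](CCB2C3CCCC2CCC3)C(C)(C)O1
F6 | step 14 | methyl (2S)-2-[(2S,4R)-4-[(3Z)-6-(tert-butyldimethylsilyloxy)-3-methylhex-3-en-1-yl]-5,5-dimethyloxolan-2-yl]-5,5-diethoxypentanoate | CCOC(CC[C@H](C(=O)OC)[C@@H]1C[C@@H](CC/C(C)=C\CCO[Si](C)(C)C(C)(C)C)C(C)(C)O1)OCC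
F7 | step 14 | methyl (2S)-5,5-diethoxy-2-[(2S,4R)-4-[(3Z)-6-hydroxy-3-methylhex-3-en-1-yl]-5,5-dimethyloxolan-2-yl]pentanoate | CCOC(CC[C@H](C(=O)OC)[C@@H]1C[C@@H](CC/C(C)=C\CCO)C(C)(C)O1)OCC
F8 | step 14 | methyl (2S)-5,5-diethoxy-2-[(2S,4R)-4-[(3Z)-6-iodo-3-methylhex-3-en-1-yl]-5,5-dimethyloxolan-2-yl]pentanoate | CCOC(CC[C@H](C(=O)OC)[C@@H]1C[C@@H](CC/C(C)=C\CCI)C(C)(C)O1)OCC
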